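## Structural features

The target is a flavone: a benzopyran-4-one (rings A and C, fused through C4a–C8a) that carries ring B on C2 through the C2–C1' bond, and it has no stereocentre. Ring A is fully substituted, with hydroxyls at C5 and C7 alternating with methoxyls at C6 and C8; ring C has a methoxyl at C3; ring B has a 2'-methoxyl and a 4',5'-catechol. With eight oxygen substituents, the free catechol and the phloroglucinol-type ring A oxidise easily to quinones, and the pyranone can be opened by hard nucleophiles at C2. The 5-OH is chelated to the C4 carbonyl, so it is slow to alkylate. The difficulty lies in the oxygen pattern and not in the skeleton: four oxygens must end as methyl ethers and four as free phenols, and the C3 oxygen sits on the carbon that most flavone assemblies leave as C–H. The ortho methoxyl of ring B twists the aryl group and crowds C2 and C3. The key step uses two facts. First, C4 is a carbonyl carbon between the aryl carbon C4a and C3, with O1 on the neighbouring C8a, so ring C is the sum of an ortho-iodophenol, carbon monoxide and a terminal arylalkyne. Second, ring A is mirror-symmetric about the line through C4a and C7 (the oxygen on C5 matches O1 on C8a, and the 6-OMe matches the 8-OMe), so the iodophenol partner needs no differentiation of its two ortho oxygens.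

## Logic of the disconnections

22 to 21: the four benzyl–oxygen bonds at O5, O7, O4' and O5' are cut. These four phenols would be oxidised or alkylated in every earlier step, and benzyl can be removed without touching four methyl ethers. One operation then uncovers the whole target. The forward hydrogenolysis must spare the C2=C3 bond, and the product must be kept from air.

21 to 20: the O–CH3 bond at C3 is cut. In 20 the C3 hydroxyl is the only acidic site, so methylation is unambiguous. The forward step needs only a mild base so that the pyranone is not opened.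

20 to 18 (through 19): the C3–O bond is cut. C3 starts as the terminal CH of an alkyne, so its oxygen has to be added after ring closure. The C2=C3 bond of 18 is an enol ether and the most nucleophilic alkene in the molecule, so electrophilic oxygen transfer gives 19, which opens towards C2 and loses H3. The oxidant must prefer this alkene over the electron-rich rings and the benzylic C–H bonds, and no free phenol may be present.

18 to 17: the benzyl–oxygen bonds at O5 and O7 are cut. The phenols of 17 would not survive the oxidation and would compete in the later methylation; benzyl is chosen so that these groups leave together with those of ring B. The chelated 5-OH demands forcing alkylation, and C-alkylation is excluded because ring A has no free carbon.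

17 to 6, 13 and 14: the bonds C4a–C4, C4–C3 and O1–C2 are cut. This is the key disconnection: ring C falls apart into two benzene derivatives and 14, the route becomes convergent, and the symmetry of 6 rules out a regioisomer. The forward step must favour carbonylation over direct alkynylation and over amide formation, and ring closure must be 6-endo.

6 to 4 (through 5): the C–I bond and the three acetyl–oxygen bonds are cut. The only free ring position of 4 lies between two hydroxyls and para to the third, so iodination has one possible site. The acetates make the iodide storable and are lost in the key step without a separate operation. Iodination must outrun oxidation of the triol, so it is run cold and the product is acetylated in the same flask.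

4 to 3 to 2 to 1: the three benzyl–oxygen bonds, then the two aryl C–OMe bonds, then the two C–Br bonds are cut. In 1 every free position is activated by three ether oxygens; two of the three equivalent positions are brominated and turned into methoxyls, while benzyl keeps the other three oxygens distinct. This leads back to a commercial symmetric ether. The forward steps must stop at dibromination and must achieve a double copper-mediated substitution at crowded, electron-rich carbons without reduction.

13 to 12: the bond between the two alkyne carbons is cut, a one-carbon homologation of an aldehyde. The aldehyde is not enolisable, so basic methanol is tolerated.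

12 to 10 (through 11): the aryl–CHO bond is cut. In 10 the carbon ortho to the methoxyl and para to a benzyloxy group is the only one with both an ortho and a para donor, so formylation has one favoured site. The forward step must avoid strong Lewis acids to keep the benzyl ethers.

10 to 9 to 7 (through 8): the O–CH3 bond and then the aryl C–O bond are cut. The formyl group of a cheap protected catechol aldehyde is turned into the oxygen that becomes the 2'-methoxyl. The forward oxidation needs aryl migration rather than hydride migration, which the para benzyloxy group secures.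

## Other disconnections considered

Alternative 1: The cut removes C3 from ring C and leads back to 4,6-bis(benzyloxy)-2-[4,5-bis(benzyloxy)-2-methoxyphenyl]-5,7-dimethoxy-1-benzofuran-3(2H)-one A1, used as its silyl enol ether {[4,6-bis(benzyloxy)-2-[4,5-bis(benzyloxy)-2-methoxyphenyl]-5,7-dimethoxy-1-benzofuran-3-yl]oxy}(tert-butyl)dimethylsilane A2. In the forward key step dibromocarbene (bromoform, KOtBu) would add to the C2=C3 bond of A2, and the dibromocyclopropane would open with loss of bromide and silyl to give 5,7-bis(benzyloxy)-2-[4,5-bis(benzyloxy)-2-methoxyphenyl]-3-bromo-6,8-dimethoxy-4H-chromen-4-one A3, forming C2–C3 and C3–C4 in a Ciamician–Dennstedt-type expansion.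
- In its favour: C3 arrives as C–Br, so one copper-mediated methoxylation should lead to 21, and the phenols are already benzylated. On the end game this plan is the better one, with two steps after ring closure against four, and it needs neither carbon monoxide nor a peroxide.
- Against it: A1 requires a ring A in which the furan oxygen is distinguished from the two benzylated oxygens, so the symmetry of ring A is used up early and a longer linear sequence is needed. 2-Arylbenzofuranones autoxidise readily at C2. The carbene has to add to a fully substituted, crowded double bond that is part of an aromatic furan, under strongly basic conditions and with a reagent that can also attack ring B.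
- Comparison: both plans are regiochemically unambiguous. The chosen plan is convergent and uses symmetric ring A chemistry, whereas the alternative spends its steps before the key step, so its shorter end game is expected to be offset by the longer approach to A1.

Alternative 2: The cut is C8–C8a together with the whole of ring A, which is built from a squarate. 2-[4,5-Bis(benzyloxy)-2-methoxyphenyl]-5-bromo-3-methoxy-4H-pyran-4-one A4 would be metallated and added to 3-tert-butoxy-4-methoxycyclobut-3-ene-1,2-dione A5 to give racemic 2-tert-butoxy-4-hydroxy-3-methoxy-4-{6-[4,5-bis(benzyloxy)-2-methoxyphenyl]-5-methoxy-4-oxo-4H-pyran-3-yl}cyclobut-2-en-1-one A6. Heating A6 would open the four-membered ring to a vinylketene, and 6π closure onto the pyranone carbon next to the ring oxygen followed by tautomerisation would give 2-[4,5-bis(benzyloxy)-2-methoxyphenyl]-7-tert-butoxy-5,8-dihydroxy-3,6-dimethoxy-4H-chromen-4-one A7.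
- In its favour: every oxygen of ring A is placed by the mechanism, the C3 methoxyl is present from the start, and no metal catalyst or toxic gas is needed. On regiocontrol it is the equal of the chosen plan, and on the C3 oxygen it is the better one, since no late oxidation is required.
- Against it: neither A4 nor A5 is commercial, and A4 needs its own multistep synthesis. The metallated pyranone is a fragile species that must be made and used at low temperature. Addition to A5 must select the carbonyl remote from the tert-butoxy group. A7 is a 5,8-hydroquinone that oxidises easily to the quinone and still needs selective 8-O-methylation, acidic loss of tert-butyl and debenzylation.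
- Comparison: the chosen plan gets ring A from a symmetric benzene in four operations and handles its one air-sensitive intermediate in a single flask. The alternative has an elegant ring construction, but it is expected to be longer and to pass through more sensitive compounds.

Alternative 3: The cut is O1–C8a. 2,4,6-Tribromo-3,5-dimethoxybenzoic acid A8 (as its acid chloride) would acylate the enolate of 1-[4,5-bis(benzyloxy)-2-methoxyphenyl]-2-methoxyethan-1-one A9 to give 1-[4,5-bis(benzyloxy)-2-methoxyphenyl]-2-methoxy-3-(2,4,6-tribromo-3,5-dimethoxyphenyl)propane-1,3-dione A10. In the forward key step the enolate oxygen of A10 would displace one ortho bromide under a monovalent copper catalyst (CuI) with K2CO3, an intramolecular Ullmann-type O-arylation, to give 2-[4,5-bis(benzyloxy)-2-methoxyphenyl]-5,7-dibromo-3,6,8-trimethoxy-4H-chromen-4-one A11.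
- In its favour: it uses the same symmetry of ring A (the two ortho bromides are equivalent), so on that point it is the equal of the chosen plan. It is the better one in two respects: the C3 methoxyl is carried in with A9, and A8 should be available in one step by exhaustive bromination of a commercial acid. It also avoids carbon monoxide and peroxides, and on paper it is the shortest of the four plans.
- Against it: the oxygens at C5 and C7 are still missing in A11 and must be introduced at two aryl bromides after ring closure. The C7 bromide lies between two methoxyls, and alkoxide or hydroxide at the temperatures such couplings need can add to C2 and open the pyranone. The acylation that gives A10 uses a doubly ortho-substituted benzoyl electrophile. The remaining bromides can also react with copper during the cyclisation.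
- Comparison: the chosen plan has all ring A oxygens in place before the coupling and leaves only routine protecting-group steps and one oxidation for the end. The alternative is shorter in count, but its two hardest C–O bonds come last on the most valuable intermediate.

Key step: step 9

Assumption: diethylamine is taken to cleave the three acetates of 6 at or before the ynone stage, so the non-isolated intermediates 15 and 16 are written as free triphenols; the timing does not change the product. Epoxide 19 is racemic and its SMILES shows one enantiomer.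

## Route

Step 1
Reactants: 1 1,3,5-tris(benzyloxy)benzene
Product: 2 1,3,5-tris(benzyloxy)-2,4-dibromobenzene
Conditions: N-bromosuccinimide (2.05 equiv), CH2Cl2, 0 °C to rt, dark
Reagents that add atoms: N-bromosuccinimide, O=C1CCC(=O)N1Br
Why: Electrophilic aromatic bromination; each free position of 1 is ortho to two benzyloxy groups and para to the third, any two substitutions give the same 2,4-dibromide, and the third is slowed by the two bromines and by crowding, so two equivalents at low temperature should stop at 2.

Step 2
Reactants: 2 1,3,5-tris(benzyloxy)-2,4-dibromobenzene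
Product: 3 1,3,5-tris(benzyloxy)-2,4-dimethoxybenzene
Conditions: NaOMe (10 equiv), CuBr (0.3 equiv), DMF/MeOH, 110 °C, argon
Reagents that add atoms: sodium methoxide, [Na+].[O-]C
Why: Ullmann-type methoxylation of aryl bromides by a monovalent copper methoxide; the reaction tolerates flanking alkoxy groups, and benzyl aryl ethers are inert to methoxide.

Step 3
Reactants: 3 1,3,5-tris(benzyloxy)-2,4-dimethoxybenzene
Product: 4 2,4-dimethoxybenzene-1,3,5-triol
Conditions: H2 (1 atm), 10 % Pd/C, EtOAc/MeOH, rt; filtered under argon and used at once
Reagents that add atoms: none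
Why: Catalytic hydrogenolysis of benzyl aryl ethers; the methyl ethers and the ring are untouched, and the air-sensitive triol is not stored.

Step 4
Reactants: 4 2,4-dimethoxybenzene-1,3,5-triol
Product: 6 2-iodo-4,6-dimethoxybenzene-1,3,5-triyl triacetate, via iodotriol 5 (not isolated)
Conditions: N-iodosuccinimide (1.0 equiv), MeCN, −10 °C, argon, dark; then pyridine, Ac2O, 4-(dimethylamino)pyridine (5 mol %), 0 °C to rt
Reagents that add atoms: N-iodosuccinimide, O=C1CCC(=O)N1I; acetic anhydride, CC(=O)OC(C)=O
Why: Electrophilic iodination at the only free ring position, which is ortho to two hydroxyls and para to the third, then exhaustive O-acetylation in the same flask so that the oxidation-prone iodotriol 5 is never handled; the triacetate 6 should be stable to storage.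

Step 5
Reactants: 7 3,4-bis(benzyloxy)benzaldehyde
Product: 9 3,4-bis(benzyloxy)phenol, via aryl formate 8 (not isolated)
Conditions: mCPBA (1.3 equiv), CH2Cl2, 0 °C to rt; aq. Na2SO3/NaHCO3 wash; then K2CO3 (cat.), MeOH, rt
Reagents that add atoms: 3-chloroperoxybenzoic acid (mCPBA), O=C(OO)c1cccc(Cl)c1
Why: Baeyer–Villiger oxidation of an electron-rich benzaldehyde (a Dakin-type conversion overall); the aryl group, activated by the para benzyloxy substituent, migrates in preference to hydride to give formate 8, which methanolysis cleaves to the phenol.

Step 6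
Reactants: 9 3,4-bis(benzyloxy)phenol
Product: 10 1,2-bis(benzyloxy)-4-methoxybenzene
Conditions: MeI (1.5 equiv), K2CO3 (2 equiv), acetone, reflux
Reagents that add atoms: iodomethane, CI
Why: Williamson ether synthesis on the only hydroxyl.

Step 7
Reactants: 10 1,2-bis(benzyloxy)-4-methoxybenzene
Product: 12 4,5-bis(benzyloxy)-2-methoxybenzaldehyde, via iminium chloride 11 (not isolated)
Conditions: POCl3 (1.5 equiv), DMF, 0 to 70 °C; then aq. NaOAc, rt
Reagents that add atoms: N,N-dimethylformamide, CN(C)C=O; water, O
Why: Vilsmeier–Haack formylation; the carbon ortho to the methoxyl and para to a benzyloxy group is the only one with both an ortho and a para donor and is unhindered, so the chloroiminium ion attacks there to give iminium 11, which is hydrolysed on work-up; no strong Lewis acid is present that could cleave benzyl ethers.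

Step 8
Reactants: 12 4,5-bis(benzyloxy)-2-methoxybenzaldehyde
Product: 13 1,2-bis(benzyloxy)-4-ethynyl-5-methoxybenzene
Conditions: dimethyl (1-diazo-2-oxopropyl)phosphonate (1.3 equiv), K2CO3 (2 equiv), MeOH/THF, 0 °C to rt
Reagents that add atoms: dimethyl (1-diazo-2-oxopropyl)phosphonate, CC(=O)C(=[N+]=[N-])P(=O)(OC)OC
Why: Ohira–Bestmann homologation: methanolysis of the reagent gives the anion of dimethyl (diazomethyl)phosphonate, olefination of the aldehyde gives a diazoalkene, and loss of N2 with a 1,2-hydride shift gives the terminal alkyne; the non-enolisable aldehyde and all ethers are stable to K2CO3 in methanol.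

Step 9
Reactants: 6 2-iodo-4,6-dimethoxybenzene-1,3,5-triyl triacetate; 13 1,2-bis(benzyloxy)-4-ethynyl-5-methoxybenzene; 14 carbon monoxide
Product: 17 2-[4,5-bis(benzyloxy)-2-methoxyphenyl]-5,7-dihydroxy-6,8-dimethoxy-4H-chromen-4-one, via ynone 15 (not isolated), via enaminone 16 (not isolated)
Conditions: PdCl2(PPh3)2 (5 mol %), 1,3-bis(diphenylphosphino)propane (5 mol %), thiourea (5 mol %), CO (1 atm, balloon), Et2NH, 40 °C; dilute HCl work-up
Reagents that add atoms: none
Why: PdCl2(PPh3)2 is reduced in the flask to zerovalent palladium, which inserts into the C–I bond of 6; insertion of 14 then gives an aroylpalladium iodide, favoured over direct alkynylation because the two ortho substituents slow substitution at the aryl–palladium stage. A copper-free Sonogashira-type coupling of this acyl complex with 13 (amine-assisted deprotonation of the coordinated alkyne, then reductive elimination) forms C4–C3 and, with aminolysis of the acetates by diethylamine, gives ynone 15. Diethylamine adds to the ynone at C2 to give enaminone 16, and an ortho phenoxide then attacks C2 and expels the amine, forming O1–C2. Ring C therefore closes by a 6-endo addition–elimination. The closest known reaction type is the palladium-catalysed carbonylative annulation of ortho-iodophenols or their acetates with terminal arylalkynes to flavones. No stereocentre is formed. The selectivity required is 6-endo closure to the flavone rather than 5-exo closure to an aurone, and the secondary amine secures it because in the enaminone only C2 carries a leaving group. Ring A needs no regiocontrol because the two oxygens flanking the C–I carbon are related by the mirror plane through C4a and C7, so either closure gives 17 and the other oxygen ends as the chelated 5-OH.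

Step 10
Reactants: 17 2-[4,5-bis(benzyloxy)-2-methoxyphenyl]-5,7-dihydroxy-6,8-dimethoxy-4H-chromen-4-one
Product: 18 5,7-bis(benzyloxy)-2-[4,5-bis(benzyloxy)-2-methoxyphenyl]-6,8-dimethoxy-4H-chromen-4-one
Conditions: BnBr (3 equiv), K2CO3 (4 equiv), Bu4NI (cat.), DMF, 60 °C
Reagents that add atoms: benzyl bromide, BrCc1ccccc1
Why: Williamson benzylation; the 7-OH reacts readily, the chelated 5-OH needs excess reagent and heat, and ring A has no free carbon, so C-benzylation cannot compete.

Step 11
Reactants: 18 5,7-bis(benzyloxy)-2-[4,5-bis(benzyloxy)-2-methoxyphenyl]-6,8-dimethoxy-4H-chromen-4-one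
Product: 20 5,7-bis(benzyloxy)-2-[4,5-bis(benzyloxy)-2-methoxyphenyl]-3-hydroxy-6,8-dimethoxy-4H-chromen-4-one, via epoxide 19 (not isolated)
Conditions: 2KHSO5·KHSO4·K2SO4 (Oxone), acetone, NaHCO3, Bu4NHSO4 (cat.), CH2Cl2/H2O, 0 °C to rt; then p-toluenesulfonic acid (cat.), CH2Cl2, rt
Reagents that add atoms: dimethyldioxirane, made in the flask from acetone and KHSO5, CC1(C)OO1; potassium peroxymonosulfate, [K+].[O-]S(=O)(=O)OO
Why: Epoxidation of the electron-rich C2=C3 enol ether by dimethyldioxirane generated in the flask, so that no peroxide solution is isolated; acid then opens epoxide 19 at C2 to an oxocarbenium ion stabilised by O1 and ring B, and loss of H3 gives the flavonol, which is the known dioxirane route from 5-O-protected flavones to 3-hydroxyflavones.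

Step 12
Reactants: 20 5,7-bis(benzyloxy)-2-[4,5-bis(benzyloxy)-2-methoxyphenyl]-3-hydroxy-6,8-dimethoxy-4H-chromen-4-one
Product: 21 5,7-bis(benzyloxy)-2-[4,5-bis(benzyloxy)-2-methoxyphenyl]-3,6,8-trimethoxy-4H-chromen-4-one
Conditions: MeI (2 equiv), K2CO3 (3 equiv), DMF, rt to 40 °C
Reagents that add atoms: iodomethane, CI
Why: Williamson methylation of the only free hydroxyl; K2CO3 is too mild to open the pyranone.

Step 13
Reactants: 21 5,7-bis(benzyloxy)-2-[4,5-bis(benzyloxy)-2-methoxyphenyl]-3,6,8-trimethoxy-4H-chromen-4-one
Product: 22 2-(4,5-dihydroxy-2-methoxyphenyl)-5,7-dihydroxy-3,6,8-trimethoxy-4H-chromen-4-one (5,7,4',5'-tetrahydroxy-3,6,8,2'-tetramethoxyflavone)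
Conditions: H2 (1 atm), 10 % Pd/C, EtOAc/MeOH, rt; filtered and concentrated under argon
Reagents that add atoms: none
Why: Hydrogenolysis of the four benzyl aryl ethers at one atmosphere; the tetrasubstituted C2=C3 bond of the vinylogous ester and the four methyl ethers should survive, and the catechol is protected from air during isolation.

## Compound list

1 | 1,3,5-tris(benzyloxy)benzene | c1ccc(COc2cc(OCc3ccccc3)cc(OCc3ccccc3)c2)cc1 | starting material
2 | 1,3,5-tris(benzyloxy)-2,4-dibromobenzene | Brc1c(OCc2ccccc2)cc(OCc2ccccc2)c(Br)c1OCc1ccccc1 | intermediate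
3 | 1,3,5-tris(benzyloxy)-2,4-dimethoxybenzene | COc1c(OCc2ccccc2)cc(OCc2ccccc2)c(OC)c1OCc1ccccc1 | intermediate
4 | 2,4-dimethoxybenzene-1,3,5-triol | COc1c(O)cc(O)c(OC)c1O | intermediate
5 | 2-iodo-4,6-dimethoxybenzene-1,3,5-triol | COc1c(O)c(I)c(O)c(OC)c1O | intermediate (not isolated)
6 | 2-iodo-4,6-dimethoxybenzene-1,3,5-triyl triacetate | CC(=O)Oc1c(I)c(OC(C)=O)c(OC)c(OC(C)=O)c1OC | intermediate
7 | 3,4-bis(benzyloxy)benzaldehyde | O=Cc1ccc(OCc2ccccc2)c(OCc2ccccc2)c1 | starting material
8 | 3,4-bis(benzyloxy)phenyl formate | O=COc1ccc(OCc2ccccc2)c(OCc2ccccc2)c1 | intermediate (not isolated)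
9 | 3,4-bis(benzyloxy)phenol | Oc1ccc(OCc2ccccc2)c(OCc2ccccc2)c1 | intermediate
10 | 1,2-bis(benzyloxy)-4-methoxybenzene | COc1ccc(OCc2ccccc2)c(OCc2ccccc2)c1 | intermediate
11 | [4,5-bis(benzyloxy)-2-methoxybenzylidene]dimethylammonium chloride | COc1cc(OCc2ccccc2)c(OCc2ccccc2)cc1C=[N+](C)C.[Cl-] | intermediate (not isolated)
12 | 4,5-bis(benzyloxy)-2-methoxybenzaldehyde | COc1cc(OCc2ccccc2)c(OCc2ccccc2)cc1C=O | intermediate
13 | 1,2-bis(benzyloxy)-4-ethynyl-5-methoxybenzene | C#Cc1cc(OCc2ccccc2)c(OCc2ccccc2)cc1OC | intermediate
14 | carbon monoxide | [C-]#[O+] | starting material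
15 | 3-[4,5-bis(benzyloxy)-2-methoxyphenyl]-1-(2,4,6-trihydroxy-3,5-dimethoxyphenyl)prop-2-yn-1-one | COc1cc(OCc2ccccc2)c(OCc2ccccc2)cc1C#CC(=O)c1c(O)c(OC)c(O)c(OC)c1O | intermediate (not isolated)
16 | (2E)-3-[4,5-bis(benzyloxy)-2-methoxyphenyl]-3-(diethylamino)-1-(2,4,6-trihydroxy-3,5-dimethoxyphenyl)prop-2-en-1-one | CCN(CC)/C(=C/C(=O)c1c(O)c(OC)c(O)c(OC)c1O)c1cc(OCc2ccccc2)c(OCc2ccccc2)cc1OC | intermediate (not isolated)
17 | 2-[4,5-bis(benzyloxy)-2-methoxyphenyl]-5,7-dihydroxy-6,8-dimethoxy-4H-chromen-4-one | COc1cc(OCc2ccccc2)c(OCc2ccccc2)cc1-c1cc(=O)c2c(O)c(OC)c(O)c(OC)c2o1 | intermediate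
18 | 5,7-bis(benzyloxy)-2-[4,5-bis(benzyloxy)-2-methoxyphenyl]-6,8-dimethoxy-4H-chromen-4-one | COc1cc(OCc2ccccc2)c(OCc2ccccc2)cc1-c1cc(=O)c2c(OCc3ccccc3)c(OC)c(OCc3ccccc3)c(OC)c2o1 | intermediate
19 | rac-4,6-bis(benzyloxy)-1a-[4,5-bis(benzyloxy)-2-methoxyphenyl]-3,5-dimethoxy-1a,7a-dihydro-7H-oxireno[2,3-b]chromen-7-one (the cis-fused 2,3-epoxide of 18) | COc1cc(OCc2ccccc2)c(OCc2ccccc2)cc1[C@]12O[C@H]1C(=O)c1c(OCc3ccccc3)c(OC)c(OCc3ccccc3)c(OC)c1O2 | intermediate (not isolated)
20 | 5,7-bis(benzyloxy)-2-[4,5-bis(benzyloxy)-2-methoxyphenyl]-3-hydroxy-6,8-dimethoxy-4H-chromen-4-one | COc1cc(OCc2ccccc2)c(OCc2ccccc2)cc1-c1oc2c(OC)c(OCc3ccccc3)c(OC)c(OCc3ccccc3)c2c(=O)c1O | intermediate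
21 | 5,7-bis(benzyloxy)-2-[4,5-bis(benzyloxy)-2-methoxyphenyl]-3,6,8-trimethoxy-4H-chromen-4-one | COc1cc(OCc2ccccc2)c(OCc2ccccc2)cc1-c1oc2c(OC)c(OCc3ccccc3)c(OC)c(OCc3ccccc3)c2c(=O)c1OC | intermediate
22 | 2-(4,5-dihydroxy-2-methoxyphenyl)-5,7-dihydroxy-3,6,8-trimethoxy-4H-chromen-4-one | COc1cc(O)c(O)cc1-c1oc2c(OC)c(O)c(OC)c(O)c2c(=O)c1OC | target

## Step count and risks

Total: 13 steps. Longest linear sequence: 9 steps (steps 1 to 4, then 9 to 13); the ring B branch (steps 5 to 8, then 9 to 13) has the same length.

Step 9 (key step). The aroylpalladium intermediate may be intercepted by diethylamine (aminocarbonylation to a diethylamide) faster than by the alkyne. Alternatively, oxidative addition into the doubly ortho-substituted C–I bond may become slow once the acetates are lost and the ring turns into an electron-rich phenoxide, so that alkyne dimerisation and reductive loss of iodine take over. The fallback drops the carbonylation, sets out from 4 and 12 and comes back at 18.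
- Friedel–Crafts C-acetylation of 4 (acetic acid, BF3·OEt2) at its only free position should give 1-(2,4,6-trihydroxy-3,5-dimethoxyphenyl)ethan-1-one F1.
- Benzylation with two equivalents of benzyl bromide and K2CO3 leaves one chelated ortho hydroxyl and gives 1-[2,4-bis(benzyloxy)-6-hydroxy-3,5-dimethoxyphenyl]ethan-1-one F2.
- Claisen–Schmidt condensation with 12 (KOH, ethanol) gives (2E)-3-[4,5-bis(benzyloxy)-2-methoxyphenyl]-1-[2,4-bis(benzyloxy)-6-hydroxy-3,5-dimethoxyphenyl]prop-2-en-1-one F3.
- Oxidative cyclisation with catalytic iodine in dimethyl sulfoxide at about 120 °C closes ring C to 18. The Algar–Flynn–Oyamada oxidation is avoided because chalcones with an ether at the second ortho position tend to give aurones.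

Step 2. Reductive loss of bromine may compete with the double substitution at two crowded, electron-rich carbons, and a stalled mono-substitution is possible. The fallback makes the two C–O bonds by aldehyde oxidation instead; it sets out from 1 and comes back at 3.
- Vilsmeier–Haack formylation of 1 gives 2,4,6-tris(benzyloxy)benzaldehyde F4.
- Baeyer–Villiger oxidation and methanolysis as in step 5 give 2,4,6-tris(benzyloxy)phenol F5.
- Methylation (MeI, K2CO3) gives 1,3,5-tris(benzyloxy)-2-methoxybenzene F6.
- A second formylation, at either of the two equivalent free positions, gives 2,4,6-tris(benzyloxy)-3-methoxybenzaldehyde F7.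
- A second oxidation and methanolysis give 2,4,6-tris(benzyloxy)-3-methoxyphenol F8, and methylation then gives 3.

Step 4. N-Iodosuccinimide may oxidise the very electron-rich triol to quinonoid material instead of iodinating it, because electron transfer competes with C-iodination in such phenols. The fallback iodinates before the phenols are freed; it sets out from 3 and comes back at 6.
- Iodination of 3 (N-iodosuccinimide, catalytic trifluoroacetic acid, MeCN) at its only free position gives 1,3,5-tris(benzyloxy)-2-iodo-4,6-dimethoxybenzene F9.
- The benzyl ethers are cleaved with BCl3 and pentamethylbenzene in CH2Cl2 at −78 °C, which spares the aryl iodide and the methyl ethers.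
- The resulting 5 is acetylated without isolation (Ac2O, pyridine) to give 6.

Step 11. Oxygen transfer to the crowded, twisted C2=C3 bond may be slow, so that oxidation of benzylic C–H bonds or of ring B competes, or the epoxide may rearrange instead of opening to the enol. The fallback sets out from 18 and comes back at 20.
- Deprotonation at C3 with LiN(iPr)2 in THF at −78 °C and trapping with B(OMe)3 gives dimethyl {5,7-bis(benzyloxy)-2-[4,5-bis(benzyloxy)-2-methoxyphenyl]-6,8-dimethoxy-4-oxo-4H-chromen-3-yl}boronate F10.
- Oxidation of the C–B bond with H2O2 in acetic acid gives 20.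

## Further compounds

F1 | step 9 | 1-(2,4,6-trihydroxy-3,5-dimethoxyphenyl)ethan-1-one | CC(=O)c1c(O)c(OC)c(O)c(OC)c1O
F2 | step 9 | 1-[2,4-bis(benzyloxy)-6-hydroxy-3,5-dimethoxyphenyl]ethan-1-one | CC(=O)c1c(O)c(OC)c(OCc2ccccc2)c(OC)c1OCc1ccccc1
F3 | step 9 | (2E)-3-[4,5-bis(benzyloxy)-2-methoxyphenyl]-1-[2,4-bis(benzyloxy)-6-hydroxy-3,5-dimethoxyphenyl]prop-2-en-1-one | COc1cc(OCc2ccccc2)c(OCc2ccccc2)cc1/C=C/C(=O)c1c(O)c(OC)c(OCc2ccccc2)c(OC)c1OCc1ccccc1
F4 | step 2 | 2,4,6-tris(benzyloxy)benzaldehyde | O=Cc1c(OCc2ccccc2)cc(OCc2ccccc2)cc1OCc1ccccc1
F5 | step 2 | 2,4,6-tris(benzyloxy)phenol | Oc1c(OCc2ccccc2)cc(OCc2ccccc2)cc1OCc1ccccc1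
F6 | step 2 | 1,3,5-tris(benzyloxy)-2-methoxybenzene | COc1c(OCc2ccccc2)cc(OCc2ccccc2)cc1OCc1ccccc1
F7 | step 2 | 2,4,6-tris(benzyloxy)-3-methoxybenzaldehyde | COc1c(OCc2ccccc2)cc(OCc2ccccc2)c(C=O)c1OCc1ccccc1
F8 | step 2 | 2,4,6-tris(benzyloxy)-3-methoxyphenol | COc1c(OCc2ccccc2)cc(OCc2ccccc2)c(O)c1OCc1ccccc1
F9 | step 4 | 1,3,5-tris(benzyloxy)-2-iodo-4,6-dimethoxybenzene | COc1c(OCc2ccccc2)c(I)c(OCc2ccccc2)c(OC)c1OCc1ccccc1
F10 | step 11 | dimethyl {5,7-bis(benzyloxy)-2-[4,5-bis(benzyloxy)-2-methoxyphenyl]-6,8-dimethoxy-4-oxo-4H-chromen-3-yl}boronate | COB(OC)c1c(-c2cc(OCc3ccccc3)c(OCc3ccccc3)cc2OC)oc2c(OC)c(OCc3ccccc3)c(OC)c(OCc3ccccc3)c2c1=O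
A1 | alternative 1 | rac-4,6-bis(benzyloxy)-2-[4,5-bis(benzyloxy)-2-methoxyphenyl]-5,7-dimethoxy-1-benzofuran-3(2H)-one | COc1cc(OCc2ccccc2)c(OCc2ccccc2)cc1C1Oc2c(OC)c(OCc3ccccc3)c(OC)c(OCc3ccccc3)c2C1=O
A2 | alternative 1 | {[4,6-bis(benzyloxy)-2-[4,5-bis(benzyloxy)-2-methoxyphenyl]-5,7-dimethoxy-1-benzofuran-3-yl]oxy}(tert-butyl)dimethylsilane | COc1cc(OCc2ccccc2)c(OCc2ccccc2)cc1-c1oc2c(OC)c(OCc3ccccc3)c(OC)c(OCc3ccccc3)c2c1O[Si](C)(C)C(C)(C)C
A3 | alternative 1 | 5,7-bis(benzyloxy)-2-[4,5-bis(benzyloxy)-2-methoxyphenyl]-3-bromo-6,8-dimethoxy-4H-chromen-4-one | COc1cc(OCc2ccccc2)c(OCc2ccccc2)cc1-c1oc2c(OC)c(OCc3ccccc3)c(OC)c(OCc3ccccc3)c2c(=O)c1Br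
A4 | alternative 2 | 2-[4,5-bis(benzyloxy)-2-methoxyphenyl]-5-bromo-3-methoxy-4H-pyran-4-one | COc1cc(OCc2ccccc2)c(OCc2ccccc2)cc1-c1occ(Br)c(=O)c1OC
A5 | alternative 2 | 3-tert-butoxy-4-methoxycyclobut-3-ene-1,2-dione | COC1=C(OC(C)(C)C)C(=O)C1=O
A6 | alternative 2 | rac-2-tert-butoxy-4-hydroxy-3-methoxy-4-{6-[4,5-bis(benzyloxy)-2-methoxyphenyl]-5-methoxy-4-oxo-4H-pyran-3-yl}cyclobut-2-en-1-one | COc1cc(OCc2ccccc2)c(OCc2ccccc2)cc1-c1occ(C2(O)C(OC)=C(OC(C)(C)C)C2=O)c(=O)c1OC
A7 | alternative 2 | 2-[4,5-bis(benzyloxy)-2-methoxyphenyl]-7-tert-butoxy-5,8-dihydroxy-3,6-dimethoxy-4H-chromen-4-one | COc1cc(OCc2ccccc2)c(OCc2ccccc2)cc1-c1oc2c(O)c(OC(C)(C)C)c(OC)c(O)c2c(=O)c1OC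
A8 | alternative 3 | 2,4,6-tribromo-3,5-dimethoxybenzoic acid | COc1c(Br)c(OC)c(Br)c(C(=O)O)c1Br
A9 | alternative 3 | 1-[4,5-bis(benzyloxy)-2-methoxyphenyl]-2-methoxyethan-1-one | COCC(=O)c1cc(OCc2ccccc2)c(OCc2ccccc2)cc1OC
A10 | alternative 3 | rac-1-[4,5-bis(benzyloxy)-2-methoxyphenyl]-2-methoxy-3-(2,4,6-tribromo-3,5-dimethoxyphenyl)propane-1,3-dione | COc1cc(OCc2ccccc2)c(OCc2ccccc2)cc1C(=O)C(OC)C(=O)c1c(Br)c(OC)c(Br)c(OC)c1Br
A11 | alternative 3 | 2-[4,5-bis(benzyloxy)-2-methoxyphenyl]-5,7-dibromo-3,6,8-trimethoxy-4H-chromen-4-one | COc1cc(OCc2ccccc2)c(OCc2ccccc2)cc1-c1oc2c(OC)c(Br)c(OC)c(Br)c2c(=O)c1OC
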